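**Plan**

- The retrosynthesis first cuts the bond between the two carbonyl carbons of the dione: the carbonyl on ring B comes from an aryl ester, the carbonyl on ring A from 2-hydroxy-4-methoxybenzaldehyde used as its lithiated dithiane.
- Ring B is then cut at C1–C2, C2–C3 and C4–C5. Its four neighbouring substituents (dione carbon on C1, hydroxyl on C2, prenyl on C3, hydroxyl on C4, with hydrogens on C5 and C6) are exactly what an ester-bearing vinylketene and a prenyl-substituted siloxyalkyne deliver.
- Forward: the diazo enone and the siloxyalkyne are made from open-chain esters, ring B is closed by benzannulation, ring A (bought) is attached by acylation, the dithiane is hydrolysed and the phenols are set free.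
- The target has no stereocenter and no stereogenic double bond; only the regiochemistry of the benzannulation needs control, and the polarity of the siloxyalkyne supplies it.

Key step: step 4

Remark: the diazo enone carries an electron-poor alkene that can act as a dipolarophile toward its own diazo group, so it is assumed to be made shortly before the benzannulation and kept cold, dilute and dark.

**Route**

Step 1
Reactants: 1 methyl (E)-4-oxopent-2-enoate
Product: 3 methyl (E)-7,7,7-trifluoro-4,6-dioxohept-2-enoate, via lithium enolate 2 (not isolated)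
Conditions: LiN(SiMe3)2, THF, -78 °C (slow addition of 1); CF3CO2CH2CF3, -78 °C; aq. HCl; crude 3 used directly
Reagents that add atoms: 2,2,2-trifluoroethyl trifluoroacetate, O=C(OCC(F)(F)F)C(F)(F)F
Why: Kinetic deprotonation of the only enolizable position (the methyl group) followed by Claisen-type trifluoroacetylation is the activation stage of the detrifluoroacetylative diazo transfer, and slow addition of the ketone to the base at -78 °C keeps free enone scarce so that the enolate is acylated before it can add to a second molecule in a Michael sense.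

Step 2
Reactants: 3 methyl (E)-7,7,7-trifluoro-4,6-dioxohept-2-enoate
Product: 4 methyl (E)-5-diazo-4-oxopent-2-enoate
Conditions: 4-AcNHC6H4SO2N3, Et3N, H2O (1 equiv), MeCN, rt, dark
Reagents that add atoms: 4-acetamidobenzenesulfonyl azide, CC(=O)Nc1ccc(S(=O)(=O)N=[N+]=[N-])cc1
Why: Regitz-type diazo transfer to the activated 1,3-diketone with loss of the trifluoroacetyl group as an N-sulfonyl trifluoroacetamide gives the diazo ketone under mild amine conditions that leave the E enoate alone, whereas acylation of diazomethane is ruled out because diazomethane would add to the alkene.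

Step 3
Reactants: 5 ethyl 4-methylpent-3-enoate
Product: 8 triisopropyl[(5-methylhex-4-en-1-yn-1-yl)oxy]silane, via dibromo enolate 6 (not isolated), via lithium ynolate 7 (not isolated)
Conditions: CH2Br2, lithium 2,2,6,6-tetramethylpiperidide, THF, -78 °C; LiN(SiMe3)2, -78 to -20 °C; n-BuLi, -78 to 0 °C; i-Pr3SiOTf, -78 °C to rt
Reagents that add atoms: dibromomethane, BrCBr; triisopropylsilyl trifluoromethanesulfonate, CC(C)[Si](OS(=O)(=O)C(F)(F)F)(C(C)C)C(C)C
Why: Kowalski ester homologation: LiCHBr2 adds to the ester carbonyl faster than it deprotonates the ester, bromine–lithium exchange on dibromo enolate 6 triggers the 1,2-shift of the prenyl CH2 group that gives ynolate 7, and the bulky silyl triflate traps 7 on oxygen as the isolable triisopropylsilyl ynol ether.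

Step 4
Reactants: 4 methyl (E)-5-diazo-4-oxopent-2-enoate; 8 triisopropyl[(5-methylhex-4-en-1-yn-1-yl)oxy]silane (1.3 equiv)
Product: 13 methyl 2-hydroxy-3-(3-methylbut-2-en-1-yl)-4-[(triisopropylsilyl)oxy]benzoate, via vinylketene 9 (not isolated), via vinylcyclobutenone 10 (not isolated), via dienylketene 11 (not isolated), via cyclohexadienone 12 (not isolated)
Conditions: hν (254 nm, low-pressure mercury lamp, quartz), degassed ClCH2CH2Cl, rt; then 80 °C
Reagents that add atoms: none
Why: Light expels N2 from 4 and the photochemical Wolff rearrangement moves the alkenyl group onto the former diazo carbon, giving the ester-substituted vinylketene 9. The electron-rich siloxyalkyne 8 adds its prenyl-bearing carbon to the ketene carbonyl carbon, and the regioselective [2+2] cycloaddition forms vinylcyclobutenone 10 and with it the C2–C3 and C4–C5 bonds of ring B. Four-electron electrocyclic opening of 10, by light or on warming, gives dienylketene 11, and ring B is closed by a thermal six-electron disrotatory electrocyclization that joins the ketene carbon to the ester-bearing alkene terminus (C1–C2); cyclohexadienone 12 then tautomerizes to the phenol. The closest known reaction type is the second-generation Danheiser benzannulation of alpha-diazo enones with siloxyalkynes, which gives resorcinol monosilyl ethers that carry the alkyne substituent between the two oxygens. No stereocenter is created in the product, because the only sp3 ring carbons of 10 and 12 end up aromatic. The step needs regiocontrol in the [2+2] event, which the oxygen-induced polarization of the ynol ether secures, and preference for the alkyne over the prenyl alkene, which the much higher nucleophilicity of the siloxyalkyne secures; the E enoate keeps the ester on the outside of the closing triene, and the hydrogen bond from the new hydroxyl to the ester should slow its addition to unreacted ketene.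

Step 5
Reactants: 13 methyl 2-hydroxy-3-(3-methylbut-2-en-1-yl)-4-[(triisopropylsilyl)oxy]benzoate
Product: 14 methyl 2-(methoxymethoxy)-3-(3-methylbut-2-en-1-yl)-4-[(triisopropylsilyl)oxy]benzoate
Conditions: MOMCl, i-Pr2NEt, n-Bu4NI (cat.), CH2Cl2, 40 °C
Reagents that add atoms: chloromethyl methyl ether (MOMCl), COCCl
Why: O-alkylation of the chelated phenol (MOM protection), helped by iodide catalysis through the more reactive iodomethyl ether, removes the acidic proton that would otherwise quench the carbanion of step 8 and deactivate the ester as a phenoxide.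

Step 6
Reactants: 15 2-hydroxy-4-methoxybenzaldehyde
Product: 16 2-(1,3-dithian-2-yl)-5-methoxyphenol
Conditions: HS(CH2)3SH, BF3·OEt2 (cat.), CH2Cl2, 0 °C to rt
Reagents that add atoms: propane-1,3-dithiol, SCCCS
Why: Lewis acid catalyzed dithioacetalization of the aldehyde tolerates the free phenol, which is protected only afterwards because a MOM ether would not survive BF3 in the presence of a thiol.

Step 7
Reactants: 16 2-(1,3-dithian-2-yl)-5-methoxyphenol
Product: 17 2-[4-methoxy-2-(methoxymethoxy)phenyl]-1,3-dithiane
Conditions: MOMCl, i-Pr2NEt, CH2Cl2, 0 °C to rt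
Reagents that add atoms: chloromethyl methyl ether (MOMCl), COCCl
Why: MOM protection by O-alkylation of the phenol under amine base; an acetal ether is chosen over a silyl ether because an ortho silyloxy group could migrate to the neighbouring carbanion in the next step (retro-Brook shift).

Step 8
Reactants: 17 2-[4-methoxy-2-(methoxymethoxy)phenyl]-1,3-dithiane (1.3 equiv); 14 methyl 2-(methoxymethoxy)-3-(3-methylbut-2-en-1-yl)-4-[(triisopropylsilyl)oxy]benzoate
Product: 19 {2-[4-methoxy-2-(methoxymethoxy)phenyl]-1,3-dithian-2-yl}{2-(methoxymethoxy)-3-(3-methylbut-2-en-1-yl)-4-[(triisopropylsilyl)oxy]phenyl}methanone, via lithiodithiane 18 (not isolated)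
Conditions: n-BuLi (1.2 equiv), THF, -78 to -40 °C; then 14, -78 °C to rt; aq. NH4Cl
Reagents that add atoms: none
Why: Corey–Seebach umpolung: n-BuLi removes the sulfur-stabilized benzylic proton at low temperature well before ring lithiation between the two ethers can compete, and the acyl anion equivalent 18 is acylated by the methyl ester to a hindered, non-enolizable ketone that cannot take up a second anion.

Step 9
Reactants: 19 the acyl dithiane from step 8
Product: 20 1-[4-methoxy-2-(methoxymethoxy)phenyl]-2-{2-(methoxymethoxy)-3-(3-methylbut-2-en-1-yl)-4-[(triisopropylsilyl)oxy]phenyl}ethane-1,2-dione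
Conditions: PhI(OCOCF3)2, NaHCO3, MeCN–H2O (9:1), 0 °C
Reagents that add atoms: water, O
Why: Oxidative dithiane hydrolysis with a trivalent iodine reagent: sulfur is activated as an iodosulfonium ion and water captures the thionium ion, and this fast sulfur oxidation in buffered aqueous MeCN at 0 °C should leave the trisubstituted alkene, the MOM ethers and the aryl silyl ether untouched.

Step 10
Reactants: 20 the bis-MOM dione from step 9
Product: 21 1-(2-hydroxy-4-methoxyphenyl)-2-{2-hydroxy-3-(3-methylbut-2-en-1-yl)-4-[(triisopropylsilyl)oxy]phenyl}ethane-1,2-dione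
Conditions: 3 M aq. HCl, MeOH, 40 °C
Reagents that add atoms: none
Why: Acid-catalyzed acetal exchange with methanol removes both MOM groups, each made labile by its ortho carbonyl, while the C4 oxygen of ring B is still silylated and the freed C2 hydroxyl is held in a hydrogen bond to the ketone, which should hold back acid-promoted cyclization of the prenyl group to a chroman.

Step 11
Reactants: 21 the silyl-protected dione from step 10
Product: 22 licoagrodione, 1-[2,4-dihydroxy-3-(3-methylbut-2-en-1-yl)phenyl]-2-(2-hydroxy-4-methoxyphenyl)ethane-1,2-dione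
Conditions: n-Bu4NF, AcOH, THF, 0 °C
Reagents that add atoms: none
Why: Fluoride-induced cleavage of the aryl silyl ether is driven by the strong Si–F bond, and the AcOH buffer keeps the 1,2-dione away from strongly basic phenoxide or hydroxide so that no benzilic acid rearrangement can set in.

**Compound list**

1 | methyl (E)-4-oxopent-2-enoate | COC(=O)/C=C/C(C)=O | starting material
2 | lithium (3E)-5-methoxy-5-oxopenta-1,3-dien-2-olate (lithium enolate of 1) | COC(=O)/C=C/C(=C)[O-].[Li+] | intermediate
3 | methyl (E)-7,7,7-trifluoro-4,6-dioxohept-2-enoate (drawn as the diketone, enolized in solution) | COC(=O)/C=C/C(=O)CC(=O)C(F)(F)F | intermediate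
4 | methyl (E)-5-diazo-4-oxopent-2-enoate | COC(=O)/C=C/C(=O)C=[N+]=[N-] | intermediate
5 | ethyl 4-methylpent-3-enoate | CCOC(=O)CC=C(C)C | starting material
6 | lithium 1,1-dibromo-5-methylhexa-1,4-dien-2-olate | CC(C)=CCC(=C(Br)Br)[O-].[Li+] | intermediate
7 | lithium 5-methylhex-4-en-1-yn-1-olate | CC(C)=CCC#C[O-].[Li+] | intermediate
8 | triisopropyl[(5-methylhex-4-en-1-yn-1-yl)oxy]silane | CC(C)=CCC#CO[Si](C(C)C)(C(C)C)C(C)C | intermediate
9 | methyl (2E)-5-oxopenta-2,4-dienoate (vinylketene) | COC(=O)/C=C/C=C=O | intermediate
10 | methyl (2E)-3-{3-(3-methylbut-2-en-1-yl)-4-oxo-2-[(triisopropylsilyl)oxy]cyclobut-2-en-1-yl}prop-2-enoate, racemic | COC(=O)/C=C/C1C(=O)C(CC=C(C)C)=C1O[Si](C(C)C)(C(C)C)C(C)C | intermediate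
11 | methyl (2E,4E)-9-methyl-6-(oxomethylidene)-5-[(triisopropylsilyl)oxy]deca-2,4,8-trienoate (dienylketene) | COC(=O)/C=C/C=C(/O[Si](C(C)C)(C(C)C)C(C)C)C(CC=C(C)C)=C=O | intermediate
12 | methyl 3-(3-methylbut-2-en-1-yl)-2-oxo-4-[(triisopropylsilyl)oxy]cyclohexa-3,5-diene-1-carboxylate, racemic | COC(=O)C1C=CC(O[Si](C(C)C)(C(C)C)C(C)C)=C(CC=C(C)C)C1=O | intermediate
13 | methyl 2-hydroxy-3-(3-methylbut-2-en-1-yl)-4-[(triisopropylsilyl)oxy]benzoate | COC(=O)c1ccc(O[Si](C(C)C)(C(C)C)C(C)C)c(CC=C(C)C)c1O | intermediate
14 | methyl 2-(methoxymethoxy)-3-(3-methylbut-2-en-1-yl)-4-[(triisopropylsilyl)oxy]benzoate | COCOc1c(C(=O)OC)ccc(O[Si](C(C)C)(C(C)C)C(C)C)c1CC=C(C)C | intermediate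
15 | 2-hydroxy-4-methoxybenzaldehyde | COc1ccc(C=O)c(O)c1 | starting material
16 | 2-(1,3-dithian-2-yl)-5-methoxyphenol | COc1ccc(C2SCCCS2)c(O)c1 | intermediate
17 | 2-[4-methoxy-2-(methoxymethoxy)phenyl]-1,3-dithiane | COCOc1cc(OC)ccc1C1SCCCS1 | intermediate
18 | {2-[4-methoxy-2-(methoxymethoxy)phenyl]-1,3-dithian-2-yl}lithium | [Li]C1(c2ccc(OC)cc2OCOC)SCCCS1 | intermediate
19 | {2-[4-methoxy-2-(methoxymethoxy)phenyl]-1,3-dithian-2-yl}{2-(methoxymethoxy)-3-(3-methylbut-2-en-1-yl)-4-[(triisopropylsilyl)oxy]phenyl}methanone | COCOc1cc(OC)ccc1C1(SCCCS1)C(=O)c1ccc(O[Si](C(C)C)(C(C)C)C(C)C)c(CC=C(C)C)c1OCOC | intermediate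
20 | 1-[4-methoxy-2-(methoxymethoxy)phenyl]-2-{2-(methoxymethoxy)-3-(3-methylbut-2-en-1-yl)-4-[(triisopropylsilyl)oxy]phenyl}ethane-1,2-dione | COCOc1cc(OC)ccc1C(=O)C(=O)c1ccc(O[Si](C(C)C)(C(C)C)C(C)C)c(CC=C(C)C)c1OCOC | intermediate
21 | 1-(2-hydroxy-4-methoxyphenyl)-2-{2-hydroxy-3-(3-methylbut-2-en-1-yl)-4-[(triisopropylsilyl)oxy]phenyl}ethane-1,2-dione | COc1ccc(C(=O)C(=O)c2ccc(O[Si](C(C)C)(C(C)C)C(C)C)c(CC=C(C)C)c2O)c(O)c1 | intermediate
22 | licoagrodione, 1-[2,4-dihydroxy-3-(3-methylbut-2-en-1-yl)phenyl]-2-(2-hydroxy-4-methoxyphenyl)ethane-1,2-dione | COc1ccc(C(=O)C(=O)c2ccc(O)c(CC=C(C)C)c2O)c(O)c1 | target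

**Step count**

Total step count: 11.
Longest linear sequence: 8 steps (steps 1, 2, 4, 5, 8, 9, 10 and 11, from compound 1).

**Steps most likely to fail**

Step 4. The diazo enone may be consumed by dipolar cycloaddition of one molecule onto the electron-poor alkene of another before the ketene is formed; light may also isomerize the enoate to the Z form, which slows the final ring closure, and the ester-bearing ketene may dimerize instead of meeting the alkyne. The fallback sets out from 8 and keeps the same ring construction, but takes the ester out of the cascade. Compound 8 is heated in toluene at 80 °C with cyclobut-2-en-1-one F1, which is distilled just before use from purchased 3-bromocyclobutanone and n-Bu3N. Thermal four-electron opening of F1 gives the parent vinylketene, and the same cycloaddition, ring opening and six-electron closure (first-generation Danheiser benzannulation) should give 2-(3-methylbut-2-en-1-yl)-3-[(triisopropylsilyl)oxy]phenol F2. MOMCl and i-Pr2NEt should convert F2 into triisopropyl[3-(methoxymethoxy)-2-(3-methylbut-2-en-1-yl)phenoxy]silane F3. Directed ortho-metalation of F3 next to the MOM ether (n-BuLi, TMEDA, THF, 0 °C) should give {2-(methoxymethoxy)-3-(3-methylbut-2-en-1-yl)-4-[(triisopropylsilyl)oxy]phenyl}lithium F4, and quenching of F4 with excess ClCO2Me comes back to the route at 14.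

Step 1. The lithium enolate may add to not yet deprotonated oxo-enoate in a Michael sense faster than it is trifluoroacetylated, so that the material is lost to oligomers. The fallback sets out from 1 and avoids a metal enolate altogether. Soft enolization (Me3SiOTf, Et3N, CH2Cl2, 0 °C) should give methyl (2E)-4-[(trimethylsilyl)oxy]penta-2,4-dienoate F5. Bromination of F5 with N-bromosuccinimide (THF, -78 to 0 °C) should give methyl (E)-5-bromo-4-oxopent-2-enoate F6. N,N'-Ditosylhydrazine and DBU (THF, 0 °C, short reaction time) then displace the bromide of F6 and build the diazo group by double sulfinate elimination, which comes back to the route at 4.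

Step 8. Addition of the hindered, sulfur-stabilized carbanion to the electron-rich, ortho-substituted benzoate may be too slow, so that proton transfer from the allylic-benzylic CH2 of the prenyl group quenches the anion and starting materials are returned. The fallback sets out from 14 and raises the electrophilicity of the acyl carbon. Reduction with i-Bu2AlH (CH2Cl2, -78 °C) should give {2-(methoxymethoxy)-3-(3-methylbut-2-en-1-yl)-4-[(triisopropylsilyl)oxy]phenyl}methanol F7, and MnO2 (CH2Cl2, rt) should oxidize F7 to 2-(methoxymethoxy)-3-(3-methylbut-2-en-1-yl)-4-[(triisopropylsilyl)oxy]benzaldehyde F8. Lithiodithiane 18 should add to F8 at -78 °C to give the racemic carbinol {2-[4-methoxy-2-(methoxymethoxy)phenyl]-1,3-dithian-2-yl}{2-(methoxymethoxy)-3-(3-methylbut-2-en-1-yl)-4-[(triisopropylsilyl)oxy]phenyl}methanol F9. Parikh–Doering oxidation of F9 (SO3·pyridine, DMSO, Et3N, CH2Cl2, 0 °C), which does not touch the thioacetal, comes back to the route at 19.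

**Further compounds**

F1 | step 4 | cyclobut-2-en-1-one | O=C1CC=C1
F2 | step 4 | 2-(3-methylbut-2-en-1-yl)-3-[(triisopropylsilyl)oxy]phenol | CC(C)=CCc1c(O)cccc1O[Si](C(C)C)(C(C)C)C(C)C
F3 | step 4 | triisopropyl[3-(methoxymethoxy)-2-(3-methylbut-2-en-1-yl)phenoxy]silane | COCOc1cccc(O[Si](C(C)C)(C(C)C)C(C)C)c1CC=C(C)C
F4 | step 4 | {2-(methoxymethoxy)-3-(3-methylbut-2-en-1-yl)-4-[(triisopropylsilyl)oxy]phenyl}lithium | [Li]c1ccc(O[Si](C(C)C)(C(C)C)C(C)C)c(CC=C(C)C)c1OCOC
F5 | step 1 | methyl (2E)-4-[(trimethylsilyl)oxy]penta-2,4-dienoate | COC(=O)/C=C/C(=C)O[Si](C)(C)C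
F6 | step 1 | methyl (E)-5-bromo-4-oxopent-2-enoate | COC(=O)/C=C/C(=O)CBr
F7 | step 8 | {2-(methoxymethoxy)-3-(3-methylbut-2-en-1-yl)-4-[(triisopropylsilyl)oxy]phenyl}methanol | COCOc1c(CO)ccc(O[Si](C(C)C)(C(C)C)C(C)C)c1CC=C(C)C
F8 | step 8 | 2-(methoxymethoxy)-3-(3-methylbut-2-en-1-yl)-4-[(triisopropylsilyl)oxy]benzaldehyde | COCOc1c(C=O)ccc(O[Si](C(C)C)(C(C)C)C(C)C)c1CC=C(C)C
F9 | step 8 | {2-[4-methoxy-2-(methoxymethoxy)phenyl]-1,3-dithian-2-yl}{2-(methoxymethoxy)-3-(3-methylbut-2-en-1-yl)-4-[(triisopropylsilyl)oxy]phenyl}methanol, racemic | COCOc1cc(OC)ccc1C1(SCCCS1)C(O)c1ccc(O[Si](C(C)C)(C(C)C)C(C)C)c(CC=C(C)C)c1OCOC
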